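**Assumption:** (−)-EGCG (bulk green-tea isolate) is taken as the cheap commercial chiral starting material. Primed locants (4', 4'') refer to the B-ring and the galloyl ring of an EGCG unit.

## Retrosynthetic overview

1. The target is a constitutional isomer of two EGCG units (C44H36O22). The one strategic cut is the diarylmethine C–C bond between the ring-opened upper half and C6 of the intact lower flavan.
2. This gives the p-quinone methide formed by C2–O1 opening of EGCG (1) as electrophile and a flavan A-ring as C-nucleophile. The lower half is first locked as the bis(diphenylmethylene) ketal 2 so that it cannot open or epimerise itself.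
3. Ring order: every carbocycle and the retained chroman are bought in 1, with three of the four stereocentres. The only rings made are two temporary 1,3-benzodioxoles (step 1).
4. The upper pyran is opened during the coupling via 3 to give 4 (step 2, fourth stereocentre by 1,2-induction). The dioxoles are removed last to give 5 (step 3).

## Route

**Step 1**
Reactants: 1 (−)-epigallocatechin gallate (EGCG)
Product: 2 EGCG bis(diphenylmethylene) ketal
Conditions: Ph2CCl2 (2.4 equiv), K2CO3 (5 equiv), MeCN, 20 °C, 16 h, Ar, dark; aq. citric acid work-up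
Reagents that add atoms: dichlorodiphenylmethane, ClC(Cl)(c1ccccc1)c1ccccc1
Why: Cyclic ketalisation (double O-alkylation) closes a five-membered benzodioxole on one vicinal hydroxyl pair of each pyrogallol ring, whereas the meta-disposed A-ring hydroxyls cannot bridge and any acyclic chloro-ether there hydrolyses on work-up; no stereocentre is touched, and tying up O-4' removes the para-hydroxyl this half would need to open to a quinone methide.

**Step 2**
Reactants: 1 (−)-epigallocatechin gallate (EGCG); 2 EGCG bis(diphenylmethylene) ketal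
Product: 4 coupled bis-ketal, via p-quinone methide 3 (not isolated)
Conditions: bis-ketal (4 equiv, excess recovered) in degassed 1,4-dioxane/0.1 M K-phosphate buffer pH 7.0 (2:1), 65 °C, Ar; EGCG (1 equiv) added over 4 h, then 2 h; AcOH quench; Sephadex LH-20, then prep. RP-HPLC
Reagents that add atoms: none
Why: At pH 7 the 4'-phenoxide of 1 expels O1 (retro-oxa-Michael, the same quinone methide through which EGCG epimerises), and this reversible opening funnels 3 into irreversible vinylogous Friedel–Crafts (1,6-conjugate) C-alkylation by the free phloroglucinol-type A-ring of 2, a net addition in which every atom of both partners ends up in 4; the galloyloxy carbon is carried over from 1 unchanged, and the new diarylmethine centre is set 1R by Felkin–Anh attack anti to the C–O(galloyl) bond of the A1,3-minimised methide (net inversion at the former C2), with the C8-linked regioisomer and the minor 1S epimer removed by chromatography.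

**Step 3**
Reactants: 4 coupled bis-ketal
Product: 5 target polyphenol
Conditions: H2 (1 atm), 20% Pd(OH)2/C, THF/MeOH (1:1), 20 °C, 3 h; filtration under Ar; RP-HPLC (0.1% HCO2H), lyophilisation
Reagents that add atoms: none
Why: Catalytic hydrogenolysis cleaves the doubly benzylic C–O bonds of both benzophenone ketals under neutral conditions that leave the galloyl esters, the diarylmethine C–H and the chroman C2–O1 bond intact, so all four stereocentres pass through unchanged.

## Compound list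

1 | (−)-epigallocatechin 3-O-gallate, (2R,3R) | O=C(O[C@@H]1Cc2c(O)cc(O)cc2O[C@@H]1c1cc(O)c(O)c(O)c1)c1cc(O)c(O)c(O)c1 | starting material

2 | (2R,3R)-5,7-dihydroxy-2-(7-hydroxy-2,2-diphenyl-1,3-benzodioxol-5-yl)chroman-3-yl 7-hydroxy-2,2-diphenyl-1,3-benzodioxole-5-carboxylate (3',4':3'',4''-bis-O-diphenylmethylene-EGCG) | Oc1cc2c(c(O)c1)C[C@@H](OC(=O)c1cc(O)c3OC(c4ccccc4)(c4ccccc4)Oc3c1)[C@@H](c1cc(O)c3OC(c4ccccc4)(c4ccccc4)Oc3c1)O2 | intermediate

3 | ring-opened EGCG p-quinone methide: (2R)-1-(3,5-dihydroxy-4-oxocyclohexa-2,5-dien-1-ylidene)-3-(2,4,6-trihydroxyphenyl)propan-2-yl 3,4,5-trihydroxybenzoate | O=C(O[C@H](Cc1c(O)cc(O)cc1O)C=C1C=C(O)C(=O)C(O)=C1)c1cc(O)c(O)c(O)c1 | intermediate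

4 | (2R,3R)-6-[(1R,2R)-1-(3,4,5-trihydroxyphenyl)-2-(3,4,5-trihydroxybenzoyloxy)-3-(2,4,6-trihydroxyphenyl)propyl]-5,7-dihydroxy-2-(7-hydroxy-2,2-diphenyl-1,3-benzodioxol-5-yl)chroman-3-yl 7-hydroxy-2,2-diphenyl-1,3-benzodioxole-5-carboxylate | O=C(O[C@H](Cc1c(O)cc(O)cc1O)[C@H](c1cc(O)c(O)c(O)c1)c1c(O)cc2c(c1O)C[C@@H](OC(=O)c1cc(O)c3OC(c4ccccc4)(c4ccccc4)Oc3c1)[C@@H](c1cc(O)c3OC(c4ccccc4)(c4ccccc4)Oc3c1)O2)c1cc(O)c(O)c(O)c1 | intermediate

5 | CNP0240551.1: (2R,3R)-6-[(1R,2R)-1-(3,4,5-trihydroxyphenyl)-2-(3,4,5-trihydroxybenzoyloxy)-3-(2,4,6-trihydroxyphenyl)propyl]-5,7-dihydroxy-2-(3,4,5-trihydroxyphenyl)chroman-3-yl 3,4,5-trihydroxybenzoate | O=C(O[C@H](Cc1c(O)cc(O)cc1O)[C@H](c1cc(O)c(O)c(O)c1)c1c(O)cc2c(c1O)C[C@@H](OC(=O)c1cc(O)c(O)c(O)c1)[C@@H](c1cc(O)c(O)c(O)c1)O2)c1cc(O)c(O)c(O)c1 | target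

## Totals

Total step count: 3. Longest linear sequence: 3 steps (1 → 2 → 4 → 5); compound 1 enters twice.

## Steps most likely to fail

**Step 2 (highest risk).** C8 of 2 is at least as nucleophilic as C6, so the wanted C6 isomer is expected to be the minor regioisomer (estimated C6:C8 about 1:2, d.r. at the new centre about 3:1). Product 4 can also be alkylated again on its free phloroglucinol ring. The fallback sets out from 2 and enforces C6 attack with a removable C8 bromine. Silylation (TBSCl, imidazole, DMF) gives the 5,7,5',5''-tetrakis-O-TBS ether of 2 F1. NBS (CH2Cl2, −20 °C) brominates the only activated A-ring position not flanked by two silyloxy groups and gives the 8-bromo tetrakis-O-TBS ether F2. TBAF/AcOH (THF, 0 °C) frees the phenols to give 8-bromo-2 F3. Coupling of F3 (4 equiv) with 1 under the step-2 conditions can then occur only at C6 and gives 8-bromo-4 F4. H2, Pd/C, NaOAc (THF/MeOH) removes the bromine together with both ketals, and the fallback comes back to the route at 5.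

**Step 1.** Base-mediated ketalisation of free EGCG may give C2 epimerisation, oxidation or incomplete bis-ketal formation. The fallback sets out from 1 and blocks only the two para-oxygens by regioselective alkylation of the most acidic hydroxyls. BnBr (2.1 equiv), KHCO3, KI, DMF, 20 °C gives 4',4''-di-O-benzyl-EGCG F5, which equally cannot form a quinone methide. Coupling of F5 (4 equiv) with 1 as in step 2 gives the 4',4''-di-O-benzyl analogue of the coupled product F6. Hydrogenolysis (H2, Pd(OH)2/C, THF/MeOH) then comes back to the route at 5.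

**Step 3.** Hydrogenolysis could stall on the hindered ketals or start to cleave the benzylic C2–O1 bond of the lower flavan. The fallback sets out from 4 and replaces reductive by solvolytic deprotection: AcOH/H2O (4:1), 60 °C, Ar (or TFA/H2O 9:1, 0 °C, 30 min). This leads directly to 5, where it rejoins the route; no new compound is made (F0).

## Further compounds

F1 | step 2 | 5,7,5',5''-tetrakis-O-(tert-butyldimethylsilyl) ether of 2 | CC(C)(C)[Si](C)(C)Oc1cc2c(c(O[Si](C)(C)C(C)(C)C)c1)C[C@@H](OC(=O)c1cc(O[Si](C)(C)C(C)(C)C)c3OC(c4ccccc4)(c4ccccc4)Oc3c1)[C@@H](c1cc(O[Si](C)(C)C(C)(C)C)c3OC(c4ccccc4)(c4ccccc4)Oc3c1)O2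

F2 | step 2 | 8-bromo-5,7,5',5''-tetrakis-O-(tert-butyldimethylsilyl) ether of 2 | CC(C)(C)[Si](C)(C)Oc1c(Br)c2c(c(O[Si](C)(C)C(C)(C)C)c1)C[C@@H](OC(=O)c1cc(O[Si](C)(C)C(C)(C)C)c3OC(c4ccccc4)(c4ccccc4)Oc3c1)[C@@H](c1cc(O[Si](C)(C)C(C)(C)C)c3OC(c4ccccc4)(c4ccccc4)Oc3c1)O2

F3 | step 2 | 8-bromo-2: (2R,3R)-8-bromo-5,7-dihydroxy-2-(7-hydroxy-2,2-diphenyl-1,3-benzodioxol-5-yl)chroman-3-yl 7-hydroxy-2,2-diphenyl-1,3-benzodioxole-5-carboxylate | Oc1c(Br)c2c(c(O)c1)C[C@@H](OC(=O)c1cc(O)c3OC(c4ccccc4)(c4ccccc4)Oc3c1)[C@@H](c1cc(O)c3OC(c4ccccc4)(c4ccccc4)Oc3c1)O2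

F4 | step 2 | 8-bromo-4 (C6-linked coupled bis-ketal with Br at C8 of the lower flavan) | O=C(O[C@H](Cc1c(O)cc(O)cc1O)[C@H](c1cc(O)c(O)c(O)c1)c1c(O)c(Br)c2c(c1O)C[C@@H](OC(=O)c1cc(O)c3OC(c4ccccc4)(c4ccccc4)Oc3c1)[C@@H](c1cc(O)c3OC(c4ccccc4)(c4ccccc4)Oc3c1)O2)c1cc(O)c(O)c(O)c1

F5 | step 1 | 4',4''-di-O-benzyl-EGCG: (2R,3R)-2-(4-benzyloxy-3,5-dihydroxyphenyl)-5,7-dihydroxychroman-3-yl 4-benzyloxy-3,5-dihydroxybenzoate | O=C(O[C@@H]1Cc2c(O)cc(O)cc2O[C@@H]1c1cc(O)c(OCc2ccccc2)c(O)c1)c1cc(O)c(OCc2ccccc2)c(O)c1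

F6 | step 1 | 4',4''-di-O-benzyl analogue of the coupled product (lower unit F5, C6-linked, 1R,2R upper unit) | O=C(O[C@H](Cc1c(O)cc(O)cc1O)[C@H](c1cc(O)c(O)c(O)c1)c1c(O)cc2c(c1O)C[C@@H](OC(=O)c1cc(O)c(OCc3ccccc3)c(O)c1)[C@@H](c1cc(O)c(OCc3ccccc3)c(O)c1)O2)c1cc(O)c(O)c(O)c1

F0 | step 3 | none | none
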